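## Analysis of the target

Target 33 is a monocyclic C22 compound built on a nine-membered carbocycle (ring atoms C1–C9). The ring carries a methyl group on C4 and formyl groups on C8 (carbon C18) and C9 (carbon C19). C1 carries a side chain that starts at the methine C10, bears the acetoxymethyl carbon C11 and runs through C12–C13 to an isopropylidene end.

The ring holds two trisubstituted alkenes in a 1,4-relationship. C4=C5 is E, that is, trans inside the nine-membered ring. C7=C8 is ring-cis (E by the CIP rules only because of the formyl group). The ring therefore has the strain of an E-cyclononene.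

There are three contiguous stereocentres. C9 (S) and C1 (S) are vicinal on the ring, with the formyl group and the side chain trans. C10 (R) lies outside the ring, next to C1.

The sensitive groups are:
- the two aldehydes: C9 is epimerisable (α to C19 and allylic), and the alcohol precursors of the 1,4-related C18/C19 pair can close to lactols;
- the skipped diene;
- the acetate, which excludes late hydride or strongly basic steps.

The hard part is closing a nine-membered ring that contains an E alkene while controlling three adjacent stereocentres, one of them exocyclic. The strategy rests on the C9–C1 bond. C9 carries a carbonyl carbon (C19) and C1 a branched chain whose C10–C12 bond can be an alkene. That is the γ,δ-unsaturated acid pattern C19–C9–C1–C10=C12 that an ester-enolate Claisen rearrangement leaves behind.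

## Retrosynthetic reasoning

**33 ⇒ 32 ⇒ 31.** Both formyl groups are taken back to primary alcohols (C18–OH, C19–OH) in diol 32, and these to the PMB ethers of 31. The aldehydes must come last because C9 epimerises easily. The forward step has to oxidise a 1,4-diol without lactol formation.

**31 ⇒ 30 ⇒ 29.** The acetate is cut to alcohol 30. The C10–H and C12–H bonds are then removed to give allylic alcohol 29 with a C10=C12 alkene. This places C10 under the control of a hydroxyl-directed, face-selective hydrogenation and creates the alkene that the Claisen retron needs. The forward hydrogenation must touch only this alkene and set 10R.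

**29 ⇒ 28 ⇒ 27 ⇒ 26.** The free C11 hydroxyl comes from silyl ether 28, the C19 PMB ether from alcohol 27, and that from acid 26. C19 is reduced here, before any acetate exists, because an ester or acid cannot be reduced selectively next to an acetate later.

**26 ⇒ 23 (key disconnection).** The ring bond C9–C1 is cut and a C12–O bond is added, with the alkene moved from C10=C12 to C1=C10. This turns the nine-membered acid into the 13-membered allylic lactone 23. The strained ring is thus made by contraction of an easily closed macrocycle. C9 and C1 are created together, and C1 is derived from a simple carbinol centre (C12). The forward reaction needs α-enolisation, a defined ketene-acetal geometry and a chair-like six-centre array.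

**23 ⇒ 21 ⇒ 20.** The lactone C19–O bond is cut to seco acid 21, which comes from methyl ester 20. Macrolactonisation is chosen over a C–C ring closure because a 13-membered ring with three alkenes closes readily.

**20 ⇒ 19 ⇒ 18 ⇒ 17 ⇒ 16.** The silyl ether comes from diol 19. The C10–C11 bond is cut to iodide 18, which comes from stannane 17. The C1–H and C10–Sn bonds are then removed to give alkyne 16. A hydroxyl-directed trans-hydrometalation must place the metal on C10 (next to the carbinol) and H on C1, anti. A hydroalumination would put the metal on C1, so the ruthenium-catalysed hydrostannation is used. The C12 hydroxyl thus serves three times: to direct tin, as the lactone oxygen, and as the source of chirality for C1.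

**16 ⇒ 15.** The C8–C9 bond is cut: the acetate arm (C9, C19) is added to alkenyl bromide 15 by coupling with a zinc ester enolate, with retention. It is added only after C6 has been joined to C5. A free C6 hydroxyl cis to this ester would lactonise, and an allyl electrophile with the acidic C9 next to it would eliminate.

**15 ⇒ 13 + 6.** The C5–C6 bond and the C4–CH3 bond are cut. This gives terminal alkyne 13 and allylic chloride 6. Syn methylmetalation of 13 sets the E C4=C5 alkene, and alkenyl–allyl coupling makes the skipped diene. Cutting C6–C7 instead would need a Z-configured β,β-disubstituted alkenyl metal that already carries the acetate arm, and no short stereodefined access to it exists.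

**13 ⇒ 12 ⇒ 10 + 9; 9 ⇒ 7.** The C12 stereocentre comes from asymmetric reduction of ynone 12. The C10–C12 bond is cut to the acetylide of diyne 10 and Weinreb amide 9, made from acid 7.

**6 ⇒ 4 ⇒ 2 ⇒ 1.** The chloride comes from allylic alcohol 4. Its C8–Br and C7–H bonds come from directed trans-hydroalumination and bromination of alkynol 2, the mono-PMB ether of diol 1. This places Br on C8 cis to C6, so the later carbon substituent C9 ends up ring-cis to C6.

## Alternatives that were turned down

**Alternative 1: anionic oxy-Cope ring expansion.**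
- Disconnection: the ring bond C6–C7 is cut and a C4–C9 bond is added, which turns the nine-membered ring into a cyclopentane. The substrate is cyclopentanol A2, with a vinyl group (C8=C7) on the carbinol carbon C9 and a methyl and a second vinyl group (C5=C6) on the neighbouring C4; the C1 side chain with C10 is already in place.
- Forward key step: the potassium alkoxide of A2 rearranges (C6–C7 formed, C4–C9 broken) to the ring-enlarged enolate and, after protonation, the E-cyclononenone A1.
- For it: the four-atom ring enlargement is driven by enolate formation and runs at low temperature. A chair array with trans vinyl groups gives the E C4=C5 alkene dependably. C1 and C10 are set on a five-membered ring, where control is easier.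
- Against it: A1 has a ketone at C9 and a saturated C6–C7–C8 segment. C19, C18, the C7=C8 alkene and the C9 stereocentre would all have to be introduced afterwards on a flexible medium ring. A2 also needs two adjacent fully substituted centres of defined relative configuration.
- Comparison: for making the strained E-alkene ring this route is at least as strong as the chosen one, because the ring arises by opening a small ring. The chosen strategy instead delivers C9 with its carbon, C1, the C7=C8 alkene and the C8 carbon in the ring-forming event, so only functional-group changes follow and the route is shorter.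

**Alternative 2: sulfone-anion allylation closing C2–C3.**
- Disconnection: the ring bond C2–C3. The substrate is the open-chain compound A4, a phenyl sulfone at C2 and a primary allylic bromide at C3, with both alkenes and C9, C1, C10 in place.
- Forward key step: deprotonation next to the sulfone and intramolecular SN2 alkylation close the ring to sulfone A3 (either C2 epimer); reductive desulfonylation follows.
- For it: all stereocentres and both alkene geometries are fixed by acyclic chemistry before the ring exists. The carbanion is soft and tolerant. A3 already has the oxidation pattern of the late intermediates of the chosen route.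
- Against it: this is a direct end-to-end closure of a nine-membered ring with an E alkene, the least favourable ring-size class for SN2 cyclisation. Dimerisation, SN2′ attack at C5 (a seven-membered ring) and elimination compete, and high dilution is needed. A4 requires the C9/C1/C10 triad on an open chain, for which the obvious tool is again an enolate Claisen. The sulfone costs steps to install and remove.
- Comparison: stereochemical certainty is higher than in the chosen strategy, which depends on the shape of a macrocyclic transition state. The chosen strategy offers ring formation by contraction of an easily closed lactone, two stereocentres made in the same event, and fewer steps.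

**Alternative 3: Grob fragmentation of a hydrindanol tosylate.**
- Disconnection: the C4=C5 alkene and the C8 carbonyl are taken back to a C4–C8 bond. This gives the cis-fused bicyclo[4.3.0]nonane A6 (angular hydroxyl on C8, angular methyl on C4, tosylate on C5).
- Forward key step: base forms the C8 alkoxide; fragmentation breaks C4–C8, forms C8=O and C4=C5 and expels tosylate, giving E-cyclononenone A5.
- For it: the fragmentation is stereospecific, so the alkene geometry follows from the relative configuration at C4 and C5. The ring is opened, not closed. The C8 ketone is well placed for conversion into the C7=C8 enal (enol triflate towards C7, then formylation). C9 and C1 can be set on a rigid bicycle.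
- Against it: A6 has six stereocentres, two of them quaternary, and three are destroyed in the key step. Building it with the exocyclic C10 centre is a long linear sequence. C9 lies α to the ketone that forms under base and can epimerise.
- Comparison: for the ring-forming event itself this alternative is stronger than the chosen one. The chosen strategy is preferred for step economy and convergence (three small acyclic pieces) and because its key step creates the C9/C1 pair instead of consuming stereocentres.

Key step: step 15

Remark on the chemistry: the absolute sense of the catalyst-controlled reduction in step 6 is assigned by analogy with simple alkynyl ketones; should the analogy fail, the antipodal ligand is used. Step 19 is written for whichever ligand enantiomer delivers 30.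

## Route

Step 1
Reactants: 1 but-2-yne-1,4-diol
Product: 2 4-[(4-methoxybenzyl)oxy]but-2-yn-1-ol
Conditions: NaH (1 equiv), 1 in excess, THF/DMF, 0 °C; PMBCl, Bu4NI (cat.), rt
Reagents that add atoms: 4-methoxybenzyl chloride, COc1ccc(CCl)cc1
Why: Williamson etherification; with the symmetric diol in excess and one equivalent of base the monoether should dominate and is separated from diol and diether.

Step 2
Reactants: 2 4-[(4-methoxybenzyl)oxy]but-2-yn-1-ol
Product: 4 (Z)-3-bromo-4-[(4-methoxybenzyl)oxy]but-2-en-1-ol, via cyclic vinylalanate 3 (not isolated)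
Conditions: Red-Al, THF, 0 °C to rt; then NBS, −78 to 0 °C
Reagents that add atoms: N-bromosuccinimide, O=C1CCC(=O)N1Br
Why: Alkoxide-directed trans-hydroalumination of a propargylic alcohol delivers hydride to the proximal carbon (C7) and places aluminium on the distal carbon (C8) in a five-membered alanate; bromodealumination with retention then puts Br on C8 cis to C6 (Z).

Step 3
Reactants: 4 (Z)-3-bromo-4-[(4-methoxybenzyl)oxy]but-2-en-1-ol
Product: 6 1-({[(Z)-2-bromo-4-chlorobut-2-en-1-yl]oxy}methyl)-4-methoxybenzene, via allylic mesylate 5 (not isolated)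
Conditions: MsCl, 2,4,6-collidine, LiCl, DMF, 0 °C
Reagents that add atoms: lithium chloride, [Li+].[Cl-]
Why: Chlorination through the mesylate under buffered conditions; SN2 displacement at the primary allylic carbon keeps the alkene geometry and leaves the vinyl bromide and the PMB ether untouched.

Step 4
Reactants: 7 4-methylpent-3-enoic acid
Product: 9 N-methoxy-N,4-dimethylpent-3-enamide, via acyl imidazolide 8 (not isolated)
Conditions: CDI, CH2Cl2, rt; then MeNHOMe·HCl
Reagents that add atoms: N,O-dimethylhydroxylamine hydrochloride, CNOC.Cl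
Why: Amide formation through the acyl imidazolide; the near-neutral conditions should not move the β,γ double bond into conjugation.

Step 5
Reactants: 10 hexa-1,5-diyne; 9 N-methoxy-N,4-dimethylpent-3-enamide
Product: 12 2-methylundec-2-ene-6,10-diyn-5-one, via lithium acetylide 11 (not isolated)
Conditions: 10 (3 equiv), n-BuLi (1 equiv), THF, −78 °C; then 9, −78 to 0 °C; aq. NH4Cl
Reagents that add atoms: none
Why: Acylation of a lithium acetylide by a Weinreb amide; the chelated tetrahedral adduct stops at the ketone, and the excess of the symmetric diyne limits double reaction.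

Step 6
Reactants: 12 2-methylundec-2-ene-6,10-diyn-5-one
Product: 13 (R)-2-methylundec-2-ene-6,10-diyn-5-ol
Conditions: Ru[(R,R)-TsDPEN](p-cymene) (cat., base-free), i-PrOH, rt
Reagents that add atoms: none
Why: Noyori asymmetric transfer hydrogenation of an alkynyl ketone; the alkynyl group is the differentiating unsaturated substituent and the (R,R)-catalyst should give the R carbinol (C12); the base-free catalyst and the fast ynone reduction should spare the skipped alkene and the remote terminal alkyne.

Step 7
Reactants: 13 (R)-2-methylundec-2-ene-6,10-diyn-5-ol; 6 1-({[(Z)-2-bromo-4-chlorobut-2-en-1-yl]oxy}methyl)-4-methoxybenzene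
Product: 15 (5R,10E,13Z)-14-bromo-15-[(4-methoxybenzyl)oxy]-2,10-dimethylpentadeca-2,10,13-trien-6-yn-5-ol, via alkenylalane 14 (not isolated)
Conditions: Me3Al, Cp2ZrCl2 (cat.), CH2Cl2, 0 °C to rt; then 6, Pd(PPh3)4 (cat.), THF, rt
Reagents that add atoms: trimethylaluminium, C[Al](C)C
Why: Negishi zirconium-catalysed methylalumination adds CH3 and Al syn across the terminal alkyne (CH3 on C4, Al on C5, E) much faster than across the internal alkyne; Pd-catalysed alkenyl–allyl coupling then joins C5 to the primary terminus C6 with retention of both alkene geometries. Pd(PPh3)4 at rt should insert into the allylic C–Cl bond and not into the vinylic C–Br bond.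

Step 8
Reactants: 15 (5R,10E,13Z)-14-bromo-15-[(4-methoxybenzyl)oxy]-2,10-dimethylpentadeca-2,10,13-trien-6-yn-5-ol
Product: 16 methyl (3E,6E,12R)-12-hydroxy-3-{[(4-methoxybenzyl)oxy]methyl}-7,15-dimethylhexadeca-3,6,14-trien-10-ynoate
Conditions: BrZnCH2CO2Me (excess), Pd2(dba)3/XPhos (cat.), THF, 50 °C
Reagents that add atoms: bromo(2-methoxy-2-oxoethyl)zinc, COC(=O)C[Zn]Br
Why: Negishi coupling of a Reformatsky reagent with an alkenyl bromide proceeds with retention at C8 and installs C9/C19 cis to C6; the excess reagent covers the free hydroxyl, which returns on work-up.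

Step 9
Reactants: 16 methyl (3E,6E,12R)-12-hydroxy-3-{[(4-methoxybenzyl)oxy]methyl}-7,15-dimethylhexadeca-3,6,14-trien-10-ynoate
Product: 17 methyl (3E,6E,10Z,12R)-12-hydroxy-3-{[(4-methoxybenzyl)oxy]methyl}-7,15-dimethyl-11-(tributylstannyl)hexadeca-3,6,10,14-tetraenoate
Conditions: [Cp*RuCl]4 (cat.), Bu3SnH (slow addition), CH2Cl2, rt
Reagents that add atoms: tributyltin hydride, CCCC[SnH](CCCC)CCCC
Why: Ruthenium-catalysed hydroxyl-directed trans-hydrostannation of a propargylic alcohol adds H and Sn anti with tin on the carbon next to the carbinol (C10), so C2 ends trans to C12 as the lactone requires; the isolated trisubstituted alkenes and the ester are inert.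

Step 10
Reactants: 17 methyl (3E,6E,10Z,12R)-12-hydroxy-3-{[(4-methoxybenzyl)oxy]methyl}-7,15-dimethyl-11-(tributylstannyl)hexadeca-3,6,10,14-tetraenoate
Product: 18 methyl (3E,6E,10Z,12R)-12-hydroxy-11-iodo-3-{[(4-methoxybenzyl)oxy]methyl}-7,15-dimethylhexadeca-3,6,10,14-tetraenoate
Conditions: I2 (1 equiv), CH2Cl2, −78 to 0 °C
Reagents that add atoms: iodine, II
Why: Iododestannylation with retention of alkene geometry; ipso attack at the C–Sn bond is much faster than any reaction of iodine with the trisubstituted alkenes at low temperature.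

Step 11
Reactants: 18 methyl (3E,6E,10Z,12R)-12-hydroxy-11-iodo-3-{[(4-methoxybenzyl)oxy]methyl}-7,15-dimethylhexadeca-3,6,10,14-tetraenoate
Product: 19 methyl (3E,6E,10E,12R)-12-hydroxy-11-(hydroxymethyl)-3-{[(4-methoxybenzyl)oxy]methyl}-7,15-dimethylhexadeca-3,6,10,14-tetraenoate
Conditions: Bu3SnCH2OH, Pd(PPh3)4 (cat.), 1,4-dioxane, 90 °C
Reagents that add atoms: (tributylstannyl)methanol, CCCC[Sn](CO)(CCCC)CCCC
Why: Stille (Migita–Kosugi) coupling with a hydroxymethylstannane replaces iodide by CH2OH with retention, giving the C1=C10 alkene with C11 cis to C2; the ester is not touched, which a carbonylation–reduction sequence could not guarantee.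

Step 12
Reactants: 19 methyl (3E,6E,10E,12R)-12-hydroxy-11-(hydroxymethyl)-3-{[(4-methoxybenzyl)oxy]methyl}-7,15-dimethylhexadeca-3,6,10,14-tetraenoate
Product: 20 methyl (3E,6E,10E,12R)-11-{[(tert-butyldimethylsilyl)oxy]methyl}-12-hydroxy-3-{[(4-methoxybenzyl)oxy]methyl}-7,15-dimethylhexadeca-3,6,10,14-tetraenoate
Conditions: TBSCl (1 equiv), imidazole, CH2Cl2, 0 °C
Reagents that add atoms: tert-butyldimethylsilyl chloride, CC(C)(C)[Si](C)(C)Cl
Why: Silylation; the primary allylic hydroxyl reacts far faster than the hindered secondary allylic C12 hydroxyl, which must stay free for lactonisation.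

Step 13
Reactants: 20 methyl (3E,6E,10E,12R)-11-{[(tert-butyldimethylsilyl)oxy]methyl}-12-hydroxy-3-{[(4-methoxybenzyl)oxy]methyl}-7,15-dimethylhexadeca-3,6,10,14-tetraenoate
Product: 21 (3E,6E,10E,12R)-11-{[(tert-butyldimethylsilyl)oxy]methyl}-12-hydroxy-3-{[(4-methoxybenzyl)oxy]methyl}-7,15-dimethylhexadeca-3,6,10,14-tetraenoic acid
Conditions: LiOH, THF/H2O, 0 °C to rt; then dil. HCl to pH 4 at 0 °C
Reagents that add atoms: lithium hydroxide, [Li+].[OH-]
Why: Saponification of the unhindered methyl ester; hydroxide addition should be faster than α-deprotonation, and the carboxylate formed is no longer prone to double-bond migration.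

Step 14
Reactants: 21 (3E,6E,10E,12R)-11-{[(tert-butyldimethylsilyl)oxy]methyl}-12-hydroxy-3-{[(4-methoxybenzyl)oxy]methyl}-7,15-dimethylhexadeca-3,6,10,14-tetraenoic acid
Product: 23 (4E,7E,11E,13R)-12-{[(tert-butyldimethylsilyl)oxy]methyl}-4-{[(4-methoxybenzyl)oxy]methyl}-8-methyl-13-(3-methylbut-2-en-1-yl)-1-oxacyclotrideca-4,7,11-trien-2-one, via mixed anhydride 22 (not isolated)
Conditions: 2-methyl-6-nitrobenzoic anhydride, DMAP, CH2Cl2, rt, slow addition of 21, high dilution
Reagents that add atoms: none
Why: Shiina macrolactonisation through the mixed anhydride at room temperature; the three alkenes pre-bend the chain towards the 13-membered ring, and the mild conditions should limit enolisation of the β,γ-unsaturated acyl donor.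

Step 15
Reactants: 23 (4E,7E,11E,13R)-12-{[(tert-butyldimethylsilyl)oxy]methyl}-4-{[(4-methoxybenzyl)oxy]methyl}-8-methyl-13-(3-methylbut-2-en-1-yl)-1-oxacyclotrideca-4,7,11-trien-2-one
Product: 26 (1S,2E,5E,9R)-9-[(2Z)-1-{[tert-butyl(dimethyl)silyl]oxy}-6-methylhepta-2,5-dien-2-yl]-2-{[(4-methoxybenzyl)oxy]methyl}-6-methylcyclonona-2,5-diene-1-carboxylic acid, via silyl ketene acetal 24 (not isolated), via trimethylsilyl ester 25 (not isolated)
Conditions: LDA, THF/DMPU, −78 °C; TMSCl; −78 °C to rt, then PhMe, 80 °C; aq. citric acid
Reagents that add atoms: none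
Why: This is an Ireland–Claisen rearrangement used as a ring contraction, a known reaction type for macrocyclic allylic lactones that is applied here to a new ring size and substitution pattern. LDA removes the doubly activated C9 proton and O-silylation gives the silyloxy diene 24 (C19=C9 conjugated with C7=C8), which on warming undergoes a concerted suprafacial [3,3] shift through O–C19=C9···C1=C10–C12: the C9–C1 bond forms as the C12–O bond breaks, and silyl ester 25 is hydrolysed to 26 on work-up. The nine-membered carbocycle is closed transannularly, by contraction of the 13-membered ring across a six-centre array, not by an end-to-end cyclisation. C1 is controlled by C12: with the prenyl group pseudo-equatorial and the ring-E C1=C10 alkene, C9 adds to the face of C1 syn to the departing oxygen, which turns 12R into the required configuration at C1 and gives the Z C10=C12 alkene. C9 is controlled by the ketene-acetal geometry and the chair array: with the silyloxy group cis to C8 (the geometry favoured in the presence of DMPU) both ring arms (C8 on C9, C2 on C1) are pseudo-equatorial, which places CO2H trans to the side chain. The selectivities needed are bonding through the α-carbon of the dienolate (only C9 can reach C1 in a six-membered array), chair over boat, and retention of the ring-cis C7=C8 geometry; the seven-atom tether with its E and ring-cis alkenes holds C9 over C1, and the in-ring E geometry of both reacting π bonds favours the chair.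

Step 16
Reactants: 26 (1S,2E,5E,9R)-9-[(2Z)-1-{[tert-butyl(dimethyl)silyl]oxy}-6-methylhepta-2,5-dien-2-yl]-2-{[(4-methoxybenzyl)oxy]methyl}-6-methylcyclonona-2,5-diene-1-carboxylic acid
Product: 27 [(1S,2E,5E,9R)-9-[(2Z)-1-{[tert-butyl(dimethyl)silyl]oxy}-6-methylhepta-2,5-dien-2-yl]-2-{[(4-methoxybenzyl)oxy]methyl}-6-methylcyclonona-2,5-dien-1-yl]methanol
Conditions: LiAlH4, THF, 0 °C to rt
Reagents that add atoms: none
Why: Hydride reduction of the carboxylic acid through its lithium carboxylate, which does not enolise at C9; silyl and PMB ethers and isolated alkenes are inert. Reduction at this stage avoids a later ester reduction in the presence of the acetate.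

Step 17
Reactants: 27 [(1S,2E,5E,9R)-9-[(2Z)-1-{[tert-butyl(dimethyl)silyl]oxy}-6-methylhepta-2,5-dien-2-yl]-2-{[(4-methoxybenzyl)oxy]methyl}-6-methylcyclonona-2,5-dien-1-yl]methanol
Product: 28 tert-butyl{[(2Z)-2-[(1R,2S,3E,6E)-2,3-bis{[(4-methoxybenzyl)oxy]methyl}-7-methylcyclonona-3,6-dien-1-yl]-6-methylhepta-2,5-dien-1-yl]oxy}dimethylsilane
Conditions: NaH, PMBCl, Bu4NI (cat.), DMF, 0 °C to rt
Reagents that add atoms: 4-methoxybenzyl chloride, COc1ccc(CCl)cc1
Why: Williamson etherification; masking the C19 hydroxyl ensures that only the C11 hydroxyl directs the hydrogenation and is acetylated, and both future aldehyde carbons can be unmasked together.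

Step 18
Reactants: 28 tert-butyl{[(2Z)-2-[(1R,2S,3E,6E)-2,3-bis{[(4-methoxybenzyl)oxy]methyl}-7-methylcyclonona-3,6-dien-1-yl]-6-methylhepta-2,5-dien-1-yl]oxy}dimethylsilane
Product: 29 (2Z)-2-[(1R,2S,3E,6E)-2,3-bis{[(4-methoxybenzyl)oxy]methyl}-7-methylcyclonona-3,6-dien-1-yl]-6-methylhepta-2,5-dien-1-ol
Conditions: TBAF, THF, 0 °C
Reagents that add atoms: none
Why: Fluoride cleavage of the silyl ether frees the allylic alcohol; PMB ethers and alkenes are unaffected.

Step 19
Reactants: 29 (2Z)-2-[(1R,2S,3E,6E)-2,3-bis{[(4-methoxybenzyl)oxy]methyl}-7-methylcyclonona-3,6-dien-1-yl]-6-methylhepta-2,5-dien-1-ol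
Product: 30 (2R)-2-[(1S,2S,3E,6E)-2,3-bis{[(4-methoxybenzyl)oxy]methyl}-7-methylcyclonona-3,6-dien-1-yl]-6-methylhept-5-en-1-ol
Conditions: Ru(OAc)2(BINAP) (cat., the enantiomer that furnishes the 10R alcohol), H2 (50 atm), MeOH, rt
Reagents that add atoms: none
Why: Noyori hydrogenation of an allylic alcohol with Ru–BINAP: hydroxyl coordination makes C10=C12 the only alkene reduced, and the catalyst selects the alkene face. The change of the C1 label from R to S is a CIP priority change only.

Step 20
Reactants: 30 (2R)-2-[(1S,2S,3E,6E)-2,3-bis{[(4-methoxybenzyl)oxy]methyl}-7-methylcyclonona-3,6-dien-1-yl]-6-methylhept-5-en-1-ol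
Product: 31 (2R)-2-[(1S,2S,3E,6E)-2,3-bis{[(4-methoxybenzyl)oxy]methyl}-7-methylcyclonona-3,6-dien-1-yl]-6-methylhept-5-en-1-yl acetate
Conditions: Ac2O, pyridine, DMAP (cat.), CH2Cl2, 0 °C
Reagents that add atoms: acetic anhydride, CC(=O)OC(C)=O
Why: Acetylation of the only free hydroxyl.

Step 21
Reactants: 31 (2R)-2-[(1S,2S,3E,6E)-2,3-bis{[(4-methoxybenzyl)oxy]methyl}-7-methylcyclonona-3,6-dien-1-yl]-6-methylhept-5-en-1-yl acetate
Product: 32 (2R)-2-[(1S,2S,3E,6E)-2,3-bis(hydroxymethyl)-7-methylcyclonona-3,6-dien-1-yl]-6-methylhept-5-en-1-yl acetate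
Conditions: DDQ, CH2Cl2/pH 7 buffer, 0 °C
Reagents that add atoms: none
Why: Oxidative cleavage of both PMB ethers through their benzylic oxocarbenium ions, which water hydrolyses before the neighbouring hydroxyl can trap them; the acetate and the alkenes should survive at 0 °C, and any over-oxidation of the allylic alcohol leads towards the target aldehyde.

Step 22
Reactants: 32 (2R)-2-[(1S,2S,3E,6E)-2,3-bis(hydroxymethyl)-7-methylcyclonona-3,6-dien-1-yl]-6-methylhept-5-en-1-yl acetate
Product: 33 (2R)-2-[(1S,2S,3E,6E)-2,3-diformyl-7-methylcyclonona-3,6-dien-1-yl]-6-methylhept-5-en-1-yl acetate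
Conditions: (COCl)2, DMSO, CH2Cl2, −78 °C; i-Pr2NEt, −78 to −30 °C; pH 7 buffer
Reagents that add atoms: none
Why: Swern oxidation converts both hydroxyls into alkoxysulfonium ions before base is added, so no aldehyde is formed next to a free hydroxyl and lactol formation in this 1,4-diol is avoided; the hindered base and cold buffered quench should limit epimerisation at C9.

## Compound list

1 | but-2-yne-1,4-diol | OCC#CCO | starting material
2 | 4-[(4-methoxybenzyl)oxy]but-2-yn-1-ol | COc1ccc(COCC#CCO)cc1 | intermediate
3 | cyclic vinylalanate (sodium salt; Al bound to the C6 oxygen and to C8, two 2-methoxyethoxy ligands) | COCCO[Al-]1(OCCOC)OCC=C1COCc1ccc(OC)cc1.[Na+] | intermediate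
4 | (Z)-3-bromo-4-[(4-methoxybenzyl)oxy]but-2-en-1-ol | OC/C=C(Br)/COCc1ccc(OC)cc1 | intermediate
5 | (Z)-3-bromo-4-[(4-methoxybenzyl)oxy]but-2-en-1-yl methanesulfonate | CS(=O)(=O)OC/C=C(Br)/COCc1ccc(OC)cc1 | intermediate
6 | 1-({[(Z)-2-bromo-4-chlorobut-2-en-1-yl]oxy}methyl)-4-methoxybenzene | ClC/C=C(Br)/COCc1ccc(OC)cc1 | intermediate
7 | 4-methylpent-3-enoic acid | CC(C)=CCC(=O)O | starting material
8 | 1-(1H-imidazol-1-yl)-4-methylpent-3-en-1-one (acyl imidazolide) | CC(C)=CCC(=O)n1ccnc1 | intermediate
9 | N-methoxy-N,4-dimethylpent-3-enamide | CC(C)=CCC(=O)N(C)OC | intermediate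
10 | hexa-1,5-diyne | C#CCCC#C | starting material
11 | lithium hexa-1,5-diyn-1-ide | [Li]C#CCCC#C | intermediate
12 | 2-methylundec-2-ene-6,10-diyn-5-one | CC(C)=CCC(=O)C#CCCC#C | intermediate
13 | (R)-2-methylundec-2-ene-6,10-diyn-5-ol | CC(C)=CC[C@@H](O)C#CCCC#C | intermediate
14 | (E)-alkenyl(dimethyl)alane from 13 (Al on C5, CH3 on C4; hydroxyl as its dimethylaluminium alkoxide; 12R) | C[Al](C)/C=C(C)/CCC#C[C@H](O[Al](C)C)CC=C(C)C | intermediate
15 | (5R,10E,13Z)-14-bromo-15-[(4-methoxybenzyl)oxy]-2,10-dimethylpentadeca-2,10,13-trien-6-yn-5-ol | COc1ccc(COC/C(Br)=C/C/C=C(C)/CCC#C[C@H](O)CC=C(C)C)cc1 | intermediate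
16 | methyl (3E,6E,12R)-12-hydroxy-3-{[(4-methoxybenzyl)oxy]methyl}-7,15-dimethylhexadeca-3,6,14-trien-10-ynoate | COC(=O)C/C(COCc1ccc(OC)cc1)=C\C/C=C(C)/CCC#C[C@H](O)CC=C(C)C | intermediate
17 | methyl (3E,6E,10Z,12R)-12-hydroxy-3-{[(4-methoxybenzyl)oxy]methyl}-7,15-dimethyl-11-(tributylstannyl)hexadeca-3,6,10,14-tetraenoate | COC(=O)C/C(COCc1ccc(OC)cc1)=C\C/C=C(C)/CC/C=C(/[C@H](O)CC=C(C)C)[Sn](CCCC)(CCCC)CCCC | intermediate
18 | methyl (3E,6E,10Z,12R)-12-hydroxy-11-iodo-3-{[(4-methoxybenzyl)oxy]methyl}-7,15-dimethylhexadeca-3,6,10,14-tetraenoate | COC(=O)C/C(COCc1ccc(OC)cc1)=C\C/C=C(C)/CC/C=C(/[C@H](O)CC=C(C)C)I | intermediate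
19 | methyl (3E,6E,10E,12R)-12-hydroxy-11-(hydroxymethyl)-3-{[(4-methoxybenzyl)oxy]methyl}-7,15-dimethylhexadeca-3,6,10,14-tetraenoate | COC(=O)C/C(COCc1ccc(OC)cc1)=C\C/C=C(C)/CC/C=C(/[C@H](O)CC=C(C)C)CO | intermediate
20 | methyl (3E,6E,10E,12R)-11-{[(tert-butyldimethylsilyl)oxy]methyl}-12-hydroxy-3-{[(4-methoxybenzyl)oxy]methyl}-7,15-dimethylhexadeca-3,6,10,14-tetraenoate | COC(=O)C/C(COCc1ccc(OC)cc1)=C\C/C=C(C)/CC/C=C(/[C@H](O)CC=C(C)C)CO[Si](C)(C)C(C)(C)C | intermediate
21 | (3E,6E,10E,12R)-11-{[(tert-butyldimethylsilyl)oxy]methyl}-12-hydroxy-3-{[(4-methoxybenzyl)oxy]methyl}-7,15-dimethylhexadeca-3,6,10,14-tetraenoic acid (seco acid) | OC(=O)C/C(COCc1ccc(OC)cc1)=C\C/C=C(C)/CC/C=C(/[C@H](O)CC=C(C)C)CO[Si](C)(C)C(C)(C)C | intermediate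
22 | mixed anhydride of 21 with 2-methyl-6-nitrobenzoic acid | Cc1cccc([N+](=O)[O-])c1C(=O)OC(=O)C/C(COCc1ccc(OC)cc1)=C\C/C=C(C)/CC/C=C(/[C@H](O)CC=C(C)C)CO[Si](C)(C)C(C)(C)C | intermediate
23 | (4E,7E,11E,13R)-12-{[(tert-butyldimethylsilyl)oxy]methyl}-4-{[(4-methoxybenzyl)oxy]methyl}-8-methyl-13-(3-methylbut-2-en-1-yl)-1-oxacyclotrideca-4,7,11-trien-2-one (13-membered lactone, key-step precursor) | O=C1C/C(COCc2ccc(OC)cc2)=C\C/C=C(C)/CC/C=C(CO[Si](C)(C)C(C)(C)C)/[C@@H](CC=C(C)C)O1 | intermediate
24 | (2Z,4E,7E,11E,13R)-12-{[(tert-butyldimethylsilyl)oxy]methyl}-4-{[(4-methoxybenzyl)oxy]methyl}-8-methyl-13-(3-methylbut-2-en-1-yl)-2-[(trimethylsilyl)oxy]-1-oxacyclotrideca-2,4,7,11-tetraene (silyl ketene acetal, silyloxy cis to C8) | C[Si](C)(C)O/C1=C\C(COCc2ccc(OC)cc2)=C/C/C=C(C)/CC/C=C(CO[Si](C)(C)C(C)(C)C)/[C@@H](CC=C(C)C)O1 | intermediate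
25 | trimethylsilyl ester of 26 | CC(C)(C)[Si](C)(C)OC/C(=C\CC=C(C)C)[C@@H]1CC/C(C)=C/C/C=C(/COCc2ccc(OC)cc2)[C@H]1C(=O)O[Si](C)(C)C | intermediate
26 | (1S,2E,5E,9R)-9-[(2Z)-1-{[tert-butyl(dimethyl)silyl]oxy}-6-methylhepta-2,5-dien-2-yl]-2-{[(4-methoxybenzyl)oxy]methyl}-6-methylcyclonona-2,5-diene-1-carboxylic acid (key-step product; CO2H on C9 trans to the side chain on C1) | CC(C)(C)[Si](C)(C)OC/C(=C\CC=C(C)C)[C@@H]1CC/C(C)=C/C/C=C(/COCc2ccc(OC)cc2)[C@H]1C(=O)O | intermediate
27 | [(1S,2E,5E,9R)-9-[(2Z)-1-{[tert-butyl(dimethyl)silyl]oxy}-6-methylhepta-2,5-dien-2-yl]-2-{[(4-methoxybenzyl)oxy]methyl}-6-methylcyclonona-2,5-dien-1-yl]methanol | CC(C)(C)[Si](C)(C)OC/C(=C\CC=C(C)C)[C@@H]1CC/C(C)=C/C/C=C(/COCc2ccc(OC)cc2)[C@H]1CO | intermediate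
28 | tert-butyl{[(2Z)-2-[(1R,2S,3E,6E)-2,3-bis{[(4-methoxybenzyl)oxy]methyl}-7-methylcyclonona-3,6-dien-1-yl]-6-methylhepta-2,5-dien-1-yl]oxy}dimethylsilane | CC(C)(C)[Si](C)(C)OC/C(=C\CC=C(C)C)[C@@H]1CC/C(C)=C/C/C=C(/COCc2ccc(OC)cc2)[C@H]1COCc1ccc(OC)cc1 | intermediate
29 | (2Z)-2-[(1R,2S,3E,6E)-2,3-bis{[(4-methoxybenzyl)oxy]methyl}-7-methylcyclonona-3,6-dien-1-yl]-6-methylhepta-2,5-dien-1-ol | OC/C(=C\CC=C(C)C)[C@@H]1CC/C(C)=C/C/C=C(/COCc2ccc(OC)cc2)[C@H]1COCc1ccc(OC)cc1 | intermediate
30 | (2R)-2-[(1S,2S,3E,6E)-2,3-bis{[(4-methoxybenzyl)oxy]methyl}-7-methylcyclonona-3,6-dien-1-yl]-6-methylhept-5-en-1-ol | OC[C@H](CCC=C(C)C)[C@@H]1CC/C(C)=C/C/C=C(/COCc2ccc(OC)cc2)[C@H]1COCc1ccc(OC)cc1 | intermediate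
31 | (2R)-2-[(1S,2S,3E,6E)-2,3-bis{[(4-methoxybenzyl)oxy]methyl}-7-methylcyclonona-3,6-dien-1-yl]-6-methylhept-5-en-1-yl acetate | CC(=O)OC[C@H](CCC=C(C)C)[C@@H]1CC/C(C)=C/C/C=C(/COCc2ccc(OC)cc2)[C@H]1COCc1ccc(OC)cc1 | intermediate
32 | (2R)-2-[(1S,2S,3E,6E)-2,3-bis(hydroxymethyl)-7-methylcyclonona-3,6-dien-1-yl]-6-methylhept-5-en-1-yl acetate | CC(=O)OC[C@H](CCC=C(C)C)[C@@H]1CC/C(C)=C/C/C=C(/CO)[C@H]1CO | intermediate
33 | (2R)-2-[(1S,2S,3E,6E)-2,3-diformyl-7-methylcyclonona-3,6-dien-1-yl]-6-methylhept-5-en-1-yl acetate | CC(=O)OC[C@H](CCC=C(C)C)[C@@H]1CC/C(C)=C/C/C=C(/C=O)[C@H]1C=O | target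

## Step count and least certain steps

Total: 22 steps. Longest linear sequence: 19 steps (steps 1–3, then 7–22, from but-2-yne-1,4-diol).

**Step 15 (key step).** The most likely failure is loss of control at C9. Silylation may fix the other ketene-acetal geometry, or the macrocycle may react through a boat array; either puts the carboxyl group cis to the side chain. The chair/boat preference of a 13-membered triene and the enolate geometry of a macrocyclic dienolate cannot be predicted with confidence. The fallback replaces kinetic control by thermodynamic control. It sets out from 23: the rearrangement is run as before, and the acid obtained, the C9-epimeric acid F1, is esterified with trimethylsilyldiazomethane to the cis methyl ester F2. This is equilibrated with NaOMe in MeOH to the trans methyl ester F3, which should be favoured because the two ring substituents avoid each other. LiAlH4 then reduces F3 and the route is rejoined at 27.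

**Step 7.** The most likely failure is incomplete discrimination in the methylalumination between the terminal alkyne and the internal alkyne next to the aluminium alkoxide, or ionisation of the bromine-bearing allyl unit with loss of the C7=C8 geometry. The fallback changes the order of bond construction so that the methylalumination sees only a hydrocarbon. It sets out from 10 and 6: hexa-1,5-diyne 10, in excess, is methylaluminated alone and the alane is coupled with 6 under palladium catalysis to the bromo dienyne F4. The terminal alkyne of F4 is deprotonated with LDA and acylated with 9 to the ynone F5. Transfer hydrogenation as in step 6 returns to the route at 15.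

**Step 14.** The most likely failure is enolisation of the activated β,γ-unsaturated acyl group by the amine base (vinylketene formation), leading to double-bond migration into conjugation and oligomerisation, since the nucleophile is a hindered secondary allylic alcohol. The fallback changes the mode of activation to a neutral, isolable thioester without amine base. It sets out from 21, which is converted with 2,2′-dipyridyl disulfide and triphenylphosphine into the S-(2-pyridyl) thioester F6. Cyclisation under high dilution with a thiophilic silver salt (Corey–Nicolaou double activation) returns to the route at 23.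

**Step 19.** The most likely failure is slow hydrogenation or poor facial selectivity. The alkene carries a branched ring substituent at its 2-position and the catalyst may be mismatched with C1; isomerisation of the allylic alcohol to the saturated aldehyde is a side process. The fallback moves to the substrate class that Ru–BINAP handles best, 2-substituted acrylic acids. It sets out from 29, which is oxidised with MnO2 to the enal F7 and with NaClO2/NaH2PO4/2-methyl-2-butene (Pinnick) to the α,β-unsaturated acid F8. Carboxylate-directed hydrogenation with Ru(OAc)2(BINAP), enantiomer chosen by the tiglic-acid precedent, gives the saturated acid F9. LiAlH4 reduction returns to the route at 30.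

**Step 22.** The most likely failure is ring closure of a transient hydroxy aldehyde to a lactol followed by over-oxidation to a lactone, or amine-induced epimerisation at C9 and migration of C7=C8 into conjugation. The fallback is a staged, base-free oxidation that uses the allylic reactivity of the C18 alcohol. It sets out from 32, which MnO2 oxidises only at the allylic position to the hydroxy enal F10; a conjugated aldehyde is a poor partner for hemiacetal formation. Buffered Dess–Martin oxidation of the remaining primary alcohol then gives 33.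

## Further compounds

F1 | step 15 | C9-epimeric acid (CO2H cis to the side chain) | CC(C)(C)[Si](C)(C)OC/C(=C\CC=C(C)C)[C@@H]1CC/C(C)=C/C/C=C(/COCc2ccc(OC)cc2)[C@@H]1C(=O)O
F2 | step 15 | cis methyl ester of F1 | CC(C)(C)[Si](C)(C)OC/C(=C\CC=C(C)C)[C@@H]1CC/C(C)=C/C/C=C(/COCc2ccc(OC)cc2)[C@@H]1C(=O)OC
F3 | step 15 | trans methyl ester (methyl ester of 26) | CC(C)(C)[Si](C)(C)OC/C(=C\CC=C(C)C)[C@@H]1CC/C(C)=C/C/C=C(/COCc2ccc(OC)cc2)[C@H]1C(=O)OC
F4 | step 7 | 1-({[(2Z,5E)-2-bromo-6-methyldeca-2,5-dien-9-yn-1-yl]oxy}methyl)-4-methoxybenzene (bromo dienyne) | COc1ccc(COC/C(Br)=C/C/C=C(C)/CCC#C)cc1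
F5 | step 7 | (10E,13Z)-14-bromo-15-[(4-methoxybenzyl)oxy]-2,10-dimethylpentadeca-2,10,13-trien-6-yn-5-one (ynone) | COc1ccc(COC/C(Br)=C/C/C=C(C)/CCC#CC(=O)CC=C(C)C)cc1
F6 | step 14 | S-(pyridin-2-yl) thioester of seco acid 21 | O=C(Sc1ccccn1)C/C(COCc1ccc(OC)cc1)=C\C/C=C(C)/CC/C=C(/[C@H](O)CC=C(C)C)CO[Si](C)(C)C(C)(C)C
F7 | step 19 | (2Z)-2-[(1R,2S,3E,6E)-2,3-bis{[(4-methoxybenzyl)oxy]methyl}-7-methylcyclonona-3,6-dien-1-yl]-6-methylhepta-2,5-dienal (enal) | O=C/C(=C\CC=C(C)C)[C@@H]1CC/C(C)=C/C/C=C(/COCc2ccc(OC)cc2)[C@H]1COCc1ccc(OC)cc1
F8 | step 19 | corresponding (2Z)-hepta-2,5-dienoic acid | OC(=O)/C(=C\CC=C(C)C)[C@@H]1CC/C(C)=C/C/C=C(/COCc2ccc(OC)cc2)[C@H]1COCc1ccc(OC)cc1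
F9 | step 19 | (2R)-2-[(1R,2S,3E,6E)-2,3-bis{[(4-methoxybenzyl)oxy]methyl}-7-methylcyclonona-3,6-dien-1-yl]-6-methylhept-5-enoic acid | OC(=O)[C@H](CCC=C(C)C)[C@@H]1CC/C(C)=C/C/C=C(/COCc2ccc(OC)cc2)[C@H]1COCc1ccc(OC)cc1
F10 | step 22 | (2R)-2-[(1S,2S,3E,6E)-3-formyl-2-(hydroxymethyl)-7-methylcyclonona-3,6-dien-1-yl]-6-methylhept-5-en-1-yl acetate (hydroxy enal) | CC(=O)OC[C@H](CCC=C(C)C)[C@@H]1CC/C(C)=C/C/C=C(/C=O)[C@H]1CO
A1 | alternative 1 | (E)-cyclonon-5-enone with the C1 side chain (product of the oxy-Cope step) | CC(C)(C)[Si](C)(C)OC[C@H](CCC=C(C)C)[C@@H]1CC/C(C)=C/CCCC1=O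
A2 | alternative 1 | cyclopentanol substrate: vinyl on the carbinol carbon C9, methyl and vinyl on C4, vinyl groups trans | CC(C)(C)[Si](C)(C)OC[C@H](CCC=C(C)C)[C@@H]1CC[C@@](C)(C=C)[C@]1(O)C=C
A3 | alternative 2 | nine-membered ring sulfone (C2 as either epimer) | CC(C)(C)[Si](C)(C)OC[C@H](CCC=C(C)C)[C@@H]1C(S(=O)(=O)c2ccccc2)C/C(C)=C/C/C=C(/COCc2ccc(OC)cc2)[C@H]1COCc3ccc(OC)cc3
A4 | alternative 2 | open-chain substrate: phenylsulfonylmethyl group on C1 (C2) and primary allylic bromide at C3 | CC(C)(C)[Si](C)(C)OC[C@H](CCC=C(C)C)[C@H](CS(=O)(=O)c1ccccc1)[C@H](COCc1ccc(OC)cc1)/C(COCc1ccc(OC)cc1)=C\C/C=C(C)/CBr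
A5 | alternative 3 | (E)-cyclonon-4-enone with C9, C1 and C10 set (product of the fragmentation) | CC(C)(C)[Si](C)(C)OC[C@H](CCC=C(C)C)[C@@H]1CC/C(C)=C/CCC(=O)[C@H]1COCc1ccc(OC)cc1
A6 | alternative 3 | cis-fused hydrindanol tosylate: angular OH on C8, angular CH3 on C4, tosylate on C5, all three on one face of the five-membered ring | CC(C)(C)[Si](C)(C)OC[C@H](CCC=C(C)C)[C@@H]1CC[C@@]2(C)[C@H](OS(=O)(=O)c3ccc(C)cc3)CC[C@@]2(O)[C@H]1COCc1ccc(OC)cc1
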